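- Picture a closed, stirred vessel at fixed temperature, holding starting material, second substrate and a trace of free catalyst, with target read as a share of the starting material charged.

all flasks: starting material 0.072 M

| run | second substrate | free catalyst | temperature | remark | time |
|---|---|---|---|---|---|
| cedar | 1.4 equiv | 0.5 mol% | −5 °C | run made earlier |  |
| oak | 2.2 equiv | 0.5 mol% | 38 °C | run made earlier |  |
| maple | 1 equiv | 1 mol% | −5 °C | run made earlier |  |
| summer | 1.00 equiv | 0.5 mol% | 50 °C |  | 5.0 h |
| dusk | 1.00 equiv | 0.5 mol% | 25 °C |  | 5.0 h |
| winter | 1.00 equiv | 0.5 mol% | 0 °C |  | 5.0 h |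
| noon | 1.00 equiv | 0.5 mol% | 75 °C |  | 5.0 h |

- cedar (time / h: target / %, starting material / %): 10.0: 0.4, 99.8; 20.0: 0.7, 99.7; 30.0: 0.2, 99.4; 40.0: 0.1, 99.2; 50.0: 0.1, 99.7; 60.0: 0.1, 99.3
- oak (time / h: target / %, starting material / %): 0.417: 0.6, 99.2; 1.50: 1.4, 97.7; 2.50: 3.6, 97.1; 4.00: 5.9, 94.8; 5.00: 7.2, 93.2; 8.00: 11.7, 88.7
- maple (time / h: target / %, starting material / %): 12.0: 0.7, 99.5; 25.0: 0.6, 99.6; 40.0: 1.5, 99.1; 50.0: 1.6, 98.9; 60.0: 1.6, 98.7

(each reading ± 0.3 percentage points)

- what was read earlier has a scatter of 0.3 percentage points, one standard deviation

1. the flask that comes out highest in amount of target, in percent of the starting material charged, or "all alike" when all lie within 1.5 percentage points (summer / dusk / winter / noon / all alike)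
2. target at the end, in percent of the starting material charged, summer
3. target at the end, in percent of the starting material charged, dusk
4. target at the end, in percent of the starting material charged, winter
5. target at the end, in percent of the starting material charged, noon

- Read oak first: its target climbs in a straight line, 7.2% at 5.00 h and 11.7% at 8.00 h. So take the clearing time: the hours that straight rate needs to turn the whole charge into target.
- Take the rate as proportional to catalyst. That is an assumption: cedar's last target reading is 0.1%, against a scatter of 0.3 percentage points.
- At 0.5 mol%, oak's readings give a clearing time of 68.4 h. Maple's readings, scaled down from 1 mol%, give 7500 h. Oak ran at 2.2 equiv of second substrate and maple at 1 equiv; carry that difference uncorrected.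
- Lay the logarithm of the clearing time straight through these two temperatures and climb the ladder. Noon takes 1.20 h, summer 18.4 h, dusk 283 h.
- Winter's clearing time, the hours for its whole charge at the straight rate, comes to 4340 h.
- Hold these against 5.0 h. Noon's clearing time is shorter than that, so expect its charge to be turned to target within the time. The others reach their time ratio: summer 27.2%, dusk 1.77%, winter 0.115%.
- The forecast also picks noon, but with 40% there, 11% for summer, 1.7% for dusk and 0.15% for winter, which differs from this reckoning at noon and summer. It warns: “The 75 °C value is the least certain, since it lies outside the data and the catalyst could die.”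
- The flask gives noon as highest: noon 99.9%, summer 39.4%, dusk 2.89%, winter 0.193%. The forecast and the flask part at noon, by 60 points.

    starting material + free catalyst ⇌ catalyst intermediate A (K = 23.0 M⁻¹, k = 54.1 M⁻¹ min⁻¹, Ea = 42.0 kJ mol⁻¹, ΔH = −12.0 kJ mol⁻¹)
    catalyst intermediate A → free catalyst + target (k = 1.08 min⁻¹, Ea = 77.0 kJ mol⁻¹)
    second substrate + free catalyst ⇌ catalyst intermediate B (K = 530 M⁻¹, k = 28.9 M⁻¹ min⁻¹, Ea = 50.0 kJ mol⁻¹, ΔH = −35.0 kJ mol⁻¹)
    catalyst intermediate B → free catalyst + second product (k = 0.753 min⁻¹, Ea = 84.0 kJ mol⁻¹)
    (constants at 50 °C)

- Winter's result, taken as an average rate over its time, gives a clearing time of 2590 h, shorter than the reckoned 4340 h. Now take the neighbour, winter with 0.3 mol% of free catalyst, and stretch that time by the loading ratio to 4310 h, which reckons 0.116% of target in 5.0 h. Catalyst intermediate B, the resting state, holds 84.8% of the catalyst charged in winter and 84.8% in the neighbour at 5.00 h. The neighbour flask gives 0.116% of target.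

The earlier runs and the new flask stem from a simulated flask for substances that don't exist; noise was put on by code.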